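## Retrosynthetic overview

1. Numbering: lactone as pyran-2-one (C2 carbonyl, C5 tiglate, C6 side chain), side chain C1'–C5'. The C3'/C4' diacetate is unmasked last from a trans-isopropylidene acetal (dioxolane).
2. Key disconnection, C2'–C3' (sp3–sp2): iridium/nickel photoredox decarboxylative vinylation. A 2,2,5-trimethyl-1,3-dioxolan-4-yl radical from a D-threonine-derived carboxylate is joined to the complete (E)-iodovinyl lactone; bond formation anti to the methyl group sets C3'.
3. The iodovinyl lactone comes from ring-closing metathesis of the acrylate of a syn diol mono-tiglate.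
4. The syn mono-tiglate (C5, C6) comes from a chromium-catalysed asymmetric γ-(tigloyloxy)allylation of (E)-3-iodoacrolein with 3-chloropropenyl tiglate (acrolein + tigloyl chloride).
5. Ring order: temporary dioxolane on the side-chain fragment, then the dihydropyranone by metathesis, then fragment union, then the dioxolane is opened.

Assumption: the salen–chromium catalyst is taken to give the same facial sense with the new tiglate donor as with the known pivalate donor; the ligand enantiomer named in step 6 is the one expected to give the (3S,4S) product, and its mirror image is used if the sense proves opposite.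

## Route

Step 1
Reactants: 1 D-threonine, (2R,3S)-2-amino-3-hydroxybutanoic acid
Product: 2 (2R,3S)-2,3-dihydroxybutanoic acid
Conditions: NaNO2, 1 M H2SO4, H2O, 0 °C to rt
Reagents that add atoms: water, O
Why: Nitrosative deamination (diazotization–hydrolysis) of an α-amino acid replaces NH2 by OH with net retention through carboxylate participation and leaves C3, the future C4' centre, untouched.

Step 2
Reactants: 2 (2R,3S)-2,3-dihydroxybutanoic acid
Product: 3 methyl (4R,5S)-2,2,5-trimethyl-1,3-dioxolane-4-carboxylate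
Conditions: Me2C(OMe)2, MeOH, TsOH·H2O (cat.), 50 °C
Reagents that add atoms: 2,2-dimethoxypropane, COC(C)(C)OC; methanol, CO
Why: One-pot Fischer esterification and transacetalization close the threo diol to the trans-dioxolane without touching either stereocentre.

Step 3
Reactants: 3 methyl (4R,5S)-2,2,5-trimethyl-1,3-dioxolane-4-carboxylate
Product: 4 potassium (4R,5S)-2,2,5-trimethyl-1,3-dioxolane-4-carboxylate
Conditions: KOH (1.0 equiv), MeOH/H2O (4:1), 0 °C to rt; evaporate, dry in vacuo
Reagents that add atoms: potassium hydroxide, [K+].[OH-]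
Why: Saponification gives the carboxylate salt in the form needed for photo-oxidation, and any epimerization at C4 is harmless because that centre becomes a radical in step 9.

Step 4
Reactants: 5 ethyl (Z)-3-iodoprop-2-enoate
Product: 7 (E)-3-iodoprop-2-enal, via (Z)-3-iodoprop-2-enal 6 (not isolated)
Conditions: iBu2AlH (1.05 equiv), CH2Cl2, −78 °C; aq. potassium sodium tartrate; then I2 (2 mol%), CH2Cl2, daylight, rt
Reagents that add atoms: none
Why: Partial ester reduction at −78 °C stops at the aldehyde (stable tetrahedral aluminate), and iodine-catalysed Z-to-E equilibration then gives the more stable E β-iodoenal.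

Step 5
Reactants: 8 acrolein (prop-2-enal); 9 tigloyl chloride, (E)-2-methylbut-2-enoyl chloride
Product: 10 3-chloroprop-1-en-1-yl (E)-2-methylbut-2-enoate (mixture of enol-ester E/Z isomers)
Conditions: ZnCl2 (2 mol%), CH2Cl2, −10 °C to rt
Reagents that add atoms: none
Why: ZnCl2-catalysed addition of an acyl chloride across acrolein (net 1,4-chloroacylation) is the established entry to 3-halopropenyl esters, and both enol-ester geometries serve as γ-acyloxyallyl donors.

Step 6
Reactants: 7 (E)-3-iodoprop-2-enal; 10 3-chloroprop-1-en-1-yl (E)-2-methylbut-2-enoate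
Product: 12 (3S,4S,5E)-4-hydroxy-6-iodohexa-1,5-dien-3-yl (E)-2-methylbut-2-enoate, via trimethylsilyl ether 11 (not isolated)
Conditions: CrCl3 (10 mol%), Mn (3 equiv), (R,R)-N,N'-bis(3,5-di-tert-butylsalicylidene)cyclohexane-1,2-diamine (10 mol%), Et3N (20 mol%), Me3SiCl (1.5 equiv), 10 (1.5 equiv), MeCN, rt; then 1 M HCl, THF, 0 °C
Reagents that add atoms: chlorotrimethylsilane, C[Si](C)(C)Cl (its silyl group is present only in 11 and is removed in the work-up)
Why: Proposed new method: catalytic asymmetric Nozaki–Hiyama-type γ-acyloxyallylation, in which salen-bound divalent chromium (regenerated by Mn) reduces the allylic chloride in two one-electron steps to a γ-(tigloyloxy)allylchromium species whose ligand-controlled addition to the aldehyde, turned over by Me3SiCl, gives the syn mono-ester and sets C5 and C6 together; the closest known reaction is the salen–chromium-catalysed addition of 3-chloropropenyl pivalate to aldehydes giving syn-alk-1-ene-3,4-diol monoesters.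

Step 7
Reactants: 12 (3S,4S,5E)-4-hydroxy-6-iodohexa-1,5-dien-3-yl (E)-2-methylbut-2-enoate; 13 acryloyl chloride (prop-2-enoyl chloride)
Product: 14 (3S,4S,5E)-6-iodo-4-(prop-2-enoyloxy)hexa-1,5-dien-3-yl (E)-2-methylbut-2-enoate
Conditions: iPr2NEt, CH2Cl2, −20 to 0 °C
Reagents that add atoms: none
Why: O-Acylation of the secondary allylic alcohol with a hindered amine and no nucleophilic catalyst avoids 1,2-migration of the tiglate and touches no stereocentre.

Step 8
Reactants: 14 (3S,4S,5E)-6-iodo-4-(prop-2-enoyloxy)hexa-1,5-dien-3-yl (E)-2-methylbut-2-enoate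
Product: 15 (2S,3S)-2-[(E)-2-iodoethenyl]-6-oxo-3,6-dihydro-2H-pyran-3-yl (E)-2-methylbut-2-enoate
Conditions: second-generation Grubbs catalyst RuCl2(=CHPh)(PCy3)(H2IMes) (5 mol%), CH2Cl2 (5 mM), 40 °C
Reagents that add atoms: none
Why: Ring-closing metathesis of the acrylate with the terminal vinyl group closes the six-membered unsaturated lactone (ring-enforced Z alkene), while the 1,2-disubstituted iodoalkene and the trisubstituted tiglate alkene are too hindered and electron-poor to engage the ruthenium carbene.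

Step 9
Reactants: 4 potassium (4R,5S)-2,2,5-trimethyl-1,3-dioxolane-4-carboxylate; 15 (2S,3S)-2-[(E)-2-iodoethenyl]-6-oxo-3,6-dihydro-2H-pyran-3-yl (E)-2-methylbut-2-enoate
Product: 16 (2S,3S)-6-oxo-2-{(E)-2-[(4S,5S)-2,2,5-trimethyl-1,3-dioxolan-4-yl]ethenyl}-3,6-dihydro-2H-pyran-3-yl (E)-2-methylbut-2-enoate
Conditions: 4 (1.5 equiv), [Ir(dF(CF3)ppy)2(dtbbpy)]PF6 (2 mol%), NiCl2(dme) (10 mol%), dtbbpy (12 mol%), DMSO (0.05 M), 450 nm LEDs, 25 °C, degassed
Reagents that add atoms: none
Why: Metallaphotoredox decarboxylative C(sp3)–C(sp2) cross-coupling, in which the excited iridium photocatalyst oxidizes the carboxylate, loss of CO2 gives the dioxolan-4-yl radical, this is captured by the alkenylnickel species formed from the E-iodoalkene (geometry retained), and C–C bond formation anti to the 5-methyl group makes both C4 epimers of 4 converge on the trans-dioxolane, setting C3' as S (the preformed salt is the only base present, which protects the lactone).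

Step 10
Reactants: 16 (2S,3S)-6-oxo-2-{(E)-2-[(4S,5S)-2,2,5-trimethyl-1,3-dioxolan-4-yl]ethenyl}-3,6-dihydro-2H-pyran-3-yl (E)-2-methylbut-2-enoate
Product: 18 (2S,3S)-2-[(1E,3S,4S)-3,4-diacetoxypent-1-en-1-yl]-6-oxo-3,6-dihydro-2H-pyran-3-yl (E)-2-methylbut-2-enoate, via diol 17 (not isolated)
Conditions: CF3CO2H/H2O (9:1), 0 °C; evaporate; then Ac2O, pyridine, DMAP (cat.), CH2Cl2, 0 °C to rt
Reagents that add atoms: acetic anhydride, CC(=O)OC(C)=O
Why: Acidic hydrolysis of the isopropylidene acetal followed in the same flask by exhaustive O-acetylation touches no stereocentre, and the lactone and tiglate tolerate aqueous acid and cold Ac2O/pyridine.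

## Compound list

1 | D-threonine, (2R,3S)-2-amino-3-hydroxybutanoic acid | C[C@H](O)[C@@H](N)C(=O)O | starting material
2 | (2R,3S)-2,3-dihydroxybutanoic acid | C[C@H](O)[C@@H](O)C(=O)O | intermediate
3 | methyl (4R,5S)-2,2,5-trimethyl-1,3-dioxolane-4-carboxylate | C[C@@H]1OC(C)(C)O[C@H]1C(=O)OC | intermediate
4 | potassium (4R,5S)-2,2,5-trimethyl-1,3-dioxolane-4-carboxylate | C[C@@H]1OC(C)(C)O[C@H]1C(=O)[O-].[K+] | intermediate
5 | ethyl (Z)-3-iodoprop-2-enoate | CCOC(=O)/C=C\I | starting material
6 | (Z)-3-iodoprop-2-enal | O=C/C=C\I | intermediate (not isolated)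
7 | (E)-3-iodoprop-2-enal | O=C/C=C/I | intermediate
8 | acrolein (prop-2-enal) | C=CC=O | starting material
9 | tigloyl chloride, (E)-2-methylbut-2-enoyl chloride | C/C=C(\C)C(Cl)=O | starting material
10 | 3-chloroprop-1-en-1-yl (E)-2-methylbut-2-enoate (enol-ester E/Z mixture) | C/C=C(\C)C(=O)OC=CCCl | intermediate
11 | (3S,4S,5E)-6-iodo-4-[(trimethylsilyl)oxy]hexa-1,5-dien-3-yl (E)-2-methylbut-2-enoate | C/C=C(\C)C(=O)O[C@@H](C=C)[C@@H](O[Si](C)(C)C)/C=C/I | intermediate (not isolated)
12 | (3S,4S,5E)-4-hydroxy-6-iodohexa-1,5-dien-3-yl (E)-2-methylbut-2-enoate | C/C=C(\C)C(=O)O[C@@H](C=C)[C@@H](O)/C=C/I | intermediate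
13 | acryloyl chloride (prop-2-enoyl chloride) | C=CC(Cl)=O | starting material
14 | (3S,4S,5E)-6-iodo-4-(prop-2-enoyloxy)hexa-1,5-dien-3-yl (E)-2-methylbut-2-enoate | C/C=C(\C)C(=O)O[C@@H](C=C)[C@@H](OC(=O)C=C)/C=C/I | intermediate
15 | (2S,3S)-2-[(E)-2-iodoethenyl]-6-oxo-3,6-dihydro-2H-pyran-3-yl (E)-2-methylbut-2-enoate | C/C=C(\C)C(=O)O[C@H]1C=CC(=O)O[C@H]1/C=C/I | intermediate
16 | (2S,3S)-6-oxo-2-{(E)-2-[(4S,5S)-2,2,5-trimethyl-1,3-dioxolan-4-yl]ethenyl}-3,6-dihydro-2H-pyran-3-yl (E)-2-methylbut-2-enoate | C/C=C(\C)C(=O)O[C@H]1C=CC(=O)O[C@H]1/C=C/[C@@H]2OC(C)(C)O[C@H]2C | intermediate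
17 | (2S,3S)-2-[(1E,3S,4S)-3,4-dihydroxypent-1-en-1-yl]-6-oxo-3,6-dihydro-2H-pyran-3-yl (E)-2-methylbut-2-enoate | C/C=C(\C)C(=O)O[C@H]1C=CC(=O)O[C@H]1/C=C/[C@H](O)[C@H](C)O | intermediate (not isolated)
18 | (2S,3S)-2-[(1E,3S,4S)-3,4-diacetoxypent-1-en-1-yl]-6-oxo-3,6-dihydro-2H-pyran-3-yl (E)-2-methylbut-2-enoate | C/C=C(\C)C(=O)O[C@H]1C=CC(=O)O[C@H]1/C=C/[C@H](OC(C)=O)[C@H](C)OC(C)=O | target

## Step count and risks

Total steps: 10. Longest linear sequence: 6 (steps 4, 6, 7, 8, 9, 10, from 5). The carboxylate branch (steps 1–3) and the allyl donor (step 5) join convergently.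

Steps most likely to fail:

**Step 9 (key coupling).** The nucleophilic dioxolanyl radical may add in conjugate fashion to C4 of the unsaturated lactone before nickel captures it. Lactone 15 is also sensitive to base-induced ring opening and loss of tiglic acid. The anti selectivity next to a methyl group may be incomplete, although the cis isomer would be separable at 16. The fallback sets out from 12 and comes back at 16. The same iridium/nickel decarboxylative coupling is run earlier, on the acyclic iodo-alcohol 12, which holds neither a lactone nor an electron-poor disubstituted alkene. With carboxylate 4 this gives (3S,4S,5E)-4-hydroxy-6-[(4S,5S)-2,2,5-trimethyl-1,3-dioxolan-4-yl]hexa-1,5-dien-3-yl (E)-2-methylbut-2-enoate F1. Acylation with acryloyl chloride 13 (iPr2NEt, CH2Cl2, −20 °C) gives (3S,4S,5E)-4-(prop-2-enoyloxy)-6-[(4S,5S)-2,2,5-trimethyl-1,3-dioxolan-4-yl]hexa-1,5-dien-3-yl (E)-2-methylbut-2-enoate F2. Ring-closing metathesis with the second-generation Grubbs catalyst RuCl2(=CHPh)(PCy3)(H2IMes) then closes the lactone to 16.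

**Step 6 (tigloyloxyallylation).** The tiglate donor is untested. By analogy with the pivalate, syn:anti is expected to be only about 4–6:1 and the ee about 90%. The β-iodoenal may exchange halide with chloride, and the mono-ester may suffer 1,2-acyl migration. The fallback sets out from 7 and comes back at 15. A Brown (Z)-γ-alkoxyallylboration is used instead: allyl methoxymethyl ether, sBuLi, THF, −78 °C; (+)-Ipc2BOMe; BF3·OEt2; then 7; NaOH/H2O2 work-up. The Z-alkoxyallylborane gives the syn product through a chair transition state, and the isopinocampheyl groups derived from (−)-α-pinene direct Re-face attack. The product is (1E,3S,4S)-1-iodo-4-(methoxymethoxy)hexa-1,5-dien-3-ol F3. Acylation with 13 gives (1E,3S,4S)-1-iodo-4-(methoxymethoxy)hexa-1,5-dien-3-yl prop-2-enoate F4. Ring-closing metathesis gives (5S,6S)-6-[(E)-2-iodoethenyl]-5-(methoxymethoxy)-5,6-dihydro-2H-pyran-2-one F5. Aqueous HCl in THF removes the methoxymethyl group to give (5S,6S)-5-hydroxy-6-[(E)-2-iodoethenyl]-5,6-dihydro-2H-pyran-2-one F6. Esterification with tigloyl chloride 9 (pyridine, DMAP cat., CH2Cl2, 0 °C) returns to 15.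

**Step 8 (metathesis beside an iodoalkene).** The iodoalkene may intercept the ruthenium carbene and kill the catalyst. The fallback sets out from 10 and comes back at 15. The halogen is masked as silicon: (E)-3-(trimethylsilyl)prop-2-enal takes the place of 7 in the step 6 protocol. This gives, through (3S,4S,5E)-6-(trimethylsilyl)-4-[(trimethylsilyl)oxy]hexa-1,5-dien-3-yl (E)-2-methylbut-2-enoate F7 (not isolated), the alcohol (3S,4S,5E)-4-hydroxy-6-(trimethylsilyl)hexa-1,5-dien-3-yl (E)-2-methylbut-2-enoate F8. Acylation with 13 gives (3S,4S,5E)-4-(prop-2-enoyloxy)-6-(trimethylsilyl)hexa-1,5-dien-3-yl (E)-2-methylbut-2-enoate F9. Ring-closing metathesis gives (2S,3S)-6-oxo-2-[(E)-2-(trimethylsilyl)ethenyl]-3,6-dihydro-2H-pyran-3-yl (E)-2-methylbut-2-enoate F10. Ipso iododesilylation with N-iodosuccinimide in (CF3)2CHOH at 0 °C, with retention of the E geometry, returns to 15.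

Further compounds

F1 | step 9 | (3S,4S,5E)-4-hydroxy-6-[(4S,5S)-2,2,5-trimethyl-1,3-dioxolan-4-yl]hexa-1,5-dien-3-yl (E)-2-methylbut-2-enoate | C/C=C(\C)C(=O)O[C@@H](C=C)[C@@H](O)/C=C/[C@@H]1OC(C)(C)O[C@H]1C
F2 | step 9 | (3S,4S,5E)-4-(prop-2-enoyloxy)-6-[(4S,5S)-2,2,5-trimethyl-1,3-dioxolan-4-yl]hexa-1,5-dien-3-yl (E)-2-methylbut-2-enoate | C/C=C(\C)C(=O)O[C@@H](C=C)[C@@H](OC(=O)C=C)/C=C/[C@@H]1OC(C)(C)O[C@H]1C
F3 | step 6 | (1E,3S,4S)-1-iodo-4-(methoxymethoxy)hexa-1,5-dien-3-ol | COCO[C@@H](C=C)[C@@H](O)/C=C/I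
F4 | step 6 | (1E,3S,4S)-1-iodo-4-(methoxymethoxy)hexa-1,5-dien-3-yl prop-2-enoate | COCO[C@@H](C=C)[C@@H](OC(=O)C=C)/C=C/I
F5 | step 6 | (5S,6S)-6-[(E)-2-iodoethenyl]-5-(methoxymethoxy)-5,6-dihydro-2H-pyran-2-one | COCO[C@H]1C=CC(=O)O[C@H]1/C=C/I
F6 | step 6 | (5S,6S)-5-hydroxy-6-[(E)-2-iodoethenyl]-5,6-dihydro-2H-pyran-2-one | O[C@H]1C=CC(=O)O[C@H]1/C=C/I
F7 | step 8 | (3S,4S,5E)-6-(trimethylsilyl)-4-[(trimethylsilyl)oxy]hexa-1,5-dien-3-yl (E)-2-methylbut-2-enoate | C/C=C(\C)C(=O)O[C@@H](C=C)[C@@H](O[Si](C)(C)C)/C=C/[Si](C)(C)C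
F8 | step 8 | (3S,4S,5E)-4-hydroxy-6-(trimethylsilyl)hexa-1,5-dien-3-yl (E)-2-methylbut-2-enoate | C/C=C(\C)C(=O)O[C@@H](C=C)[C@@H](O)/C=C/[Si](C)(C)C
F9 | step 8 | (3S,4S,5E)-4-(prop-2-enoyloxy)-6-(trimethylsilyl)hexa-1,5-dien-3-yl (E)-2-methylbut-2-enoate | C/C=C(\C)C(=O)O[C@@H](C=C)[C@@H](OC(=O)C=C)/C=C/[Si](C)(C)C
F10 | step 8 | (2S,3S)-6-oxo-2-[(E)-2-(trimethylsilyl)ethenyl]-3,6-dihydro-2H-pyran-3-yl (E)-2-methylbut-2-enoate | C/C=C(\C)C(=O)O[C@H]1C=CC(=O)O[C@H]1/C=C/[Si](C)(C)C
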